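## Analysis of the target

Sophonorol F is a 3-hydroxyisoflavanone: ring A is fused to a dihydropyranone (O1, C2, C3, C4), and C3 carries both a tertiary hydroxyl and ring B. Ring A has a phloroglucinol pattern (O1, 5-OH, 7-OMe) with a prenyl group at C8. Ring B has a resorcinol pattern (2'-OMe, 4'-OH) with a prenyl group at C3', between its two oxygens. C3 is the only stereocentre, a fully substituted (S)-carbinol carbon flanked by the C4 ketone, the C2 methylene and C1'. With no partner stereocentre, its absolute sense must come from a reagent or catalyst. It cannot epimerise through an enol, but as a tertiary benzylic α-ketol it can be lost by acid-promoted dehydration across C2–C3 or disturbed by an α-ketol shift. The two trisubstituted double bonds exclude hydrogenolysis and strong acid, because the 3'-prenyl group sits beside the 4'-hydroxyl and would cyclise onto it, and the phenols are electron-rich. The difficulties are the quaternary carbinol in one absolute configuration, two aryl–prenyl bonds at defined positions on rings that direct C-prenylation would attack unselectively, and five oxygens of which exactly two are methylated. The strategy rests on one positional fact: C8 is para to O5 on ring A and C3' is ortho to O2' on ring B, so each aryl–prenyl bond can be delivered by a sigmatropic shift from an allyl ether on an oxygen the target already has.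

## Retrosynthetic reasoning

**21 back to 20 and 19 (oxygen pattern).** No skeletal bond is cut. The 4'-hydroxyl of 21 is unmasked last from the pivalate 20, and the 2'-methyl ether of 20 comes from the free 2'-phenol of 19. This order is forced by the key step, which necessarily frees O2' when the allyl unit leaves it. At that point the 4'-oxygen is still acylated, the 5-hydroxyl is locked in a hydrogen bond to the C4 carbonyl and the 3-hydroxyl is tertiary. The forward methylation therefore has a single reactive phenol to find, and the final ester cleavage runs under base, not acid.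

**19 back to 14 (the two aryl–prenyl bonds).** The bonds cut are C8–CH2 of the ring A prenyl group and C3'–CH2 of the ring B prenyl group. They are cut here because each carbon has an oxygen in the correct sigmatropic relationship: O5 is para to C8, and O2' is ortho to C3'. In 14 the ring A unit is a prenyl ether on O5 and the ring B unit is a 1,1-dimethylallyl ether on O2'. A double [3,3] shift from O5 (to C6, then on to C8) returns the allyl unit in its linear form, and a single [3,3] shift from O2' inverts the tertiary ether into the linear prenyl group. The gain is that both C–C bonds are made in one operation on a compound whose ring system and stereocentre already exist, and that each prenyl group costs only an O-alkylation upstream. The forward reaction must run at moderate temperature beside the tertiary α-ketol, and on ring A the second shift must outrun enolisation at C6.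

**14 back to 13 (C3–C4, ring closure and stereocentre).** Cutting C3–C4 of the ketol gives the aryloxy-ketone aldehyde 13, in which the formyl carbon becomes C4 and the ketone carbon becomes C3. This is the one disconnection that opens the pyranone ring and removes the stereocentre together. The forward step is an intramolecular aldehyde–ketone benzoin under a chiral carbene catalyst, which must favour one face of the ketone.

**13 back to 4 and 12 (O1–C2).** The aryl ether bond between ring A oxygen and the methylene carbon is cut to give phenol 4 and phenacyl bromide 12. This is the most convergent cut, separating the two aromatic halves with each already carrying its allyl ether. The forward step is a Williamson etherification that must be finished before the product can condense with itself.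

**4 back to 2, 3 and 1 (ring A).** The prenyl ether of 4 is cut to the symmetrical diol 2 and prenyl bromide 3, and the methyl ether of 2 is cut to aldehyde 1. The three hydroxyls of 1 are differentiated by acidity and hydrogen bonding alone: the para hydroxyl is alkylated first, then one of two equivalent chelated hydroxyls.

**12 back to 10, 9, 6, 5 and 7 (ring B).** The C–Br bond of 12 is traced to the methyl ketone 10 through its silyl enol ether 11, so that bromination is directed to the α-carbon and away from the vinyl group. The vinyl group of 10 comes from the alkyne of 9 by semihydrogenation. The tertiary ether bond of 9 is cut to phenol 6 and the propargylic alcohol 7, used as its activated ester 8. The pivalate of 6 is placed on the only unchelated hydroxyl of ketone 5.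

## Alternatives that were turned down

**Alternative 1:** The disconnection is again C3–C4, but the carbene-catalysed benzoin is the key step and is run on a keto aldehyde A2 that already carries both C-prenyl groups, the 2'-methyl ether and two methoxymethyl ethers. It would give the bis-methoxymethyl ether A1 of the target.
- For: ring and stereocentre come from the last C–C bond-forming step, and no selective late methylation is needed. On the ring closure itself this plan is stronger, because the ketone of A2 bears only a 2'-methoxy group where the chosen route has a bulky tertiary allyl ether.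
- Against: the prenyl problem is only moved into the fragments. Ring A needs a C-prenylated aldehyde with two ortho hydroxyls told apart. Ring B needs a prenyl group between two oxygens that then receive different substituents, one of them chelated to the ketone. Each of these is a sigmatropic shift or a directed metalation plus protecting-group steps. The acetals must come off with acid at the end, where the tertiary benzylic carbinol can dehydrate across C2–C3 and the freed 4'-hydroxyl can add to the neighbouring prenyl double bond.
- Comparison: the chosen strategy uses the same ring closure as a supporting step and accepts its greater crowding. In exchange it makes both aryl–prenyl bonds in one operation from ethers that cost one step each, and it ends under base.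

**Alternative 2:** Three bonds are traced to C3 at once, C3–OH and C2–C3, with the pyranone ring left open. Rh2(OAc)4 converts the diaryl diazoketone A4 into a carbenoid, water A6 adds to give an oxonium ylide, and a chiral phosphoric acid guides its attack on formaldehyde A5. The product is the (S)-diol A3, which still needs desilylation, ring closure between the phenol and the primary alcohol, and two acetal removals.
- For: two bonds and the stereocentre form in one step from an achiral precursor, with A5 and A6 as the simplest possible building blocks. On bonds formed at the stereocentre per step it is stronger than the chosen plan.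
- Against: the carbenoid carbon sits beside an ortho-methoxy group and within reach of two prenyl double bonds, so five-membered C–H insertion into the methoxy carbon and cyclopropanation compete with capture of A6. The ylide can collapse by a 1,2-proton shift before it meets A5. A5 is small and very reactive, which leaves little for the phosphate to discriminate. A4 itself requires the fully prenylated, triply protected deoxybenzoin.
- Comparison: it is longer after the key step (four operations against two) and no shorter before it. The chosen plan offers a ring closure with precedent on this ring system and delivers the prenyl groups after the stereocentre, not before.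

**Alternative 3:** The C2–C3 bond is traced to a C–H bond of a methyl ether on C8a. Visible light excites the benzil A8, the oxygen of the carbonyl that becomes C3 abstracts hydrogen from that methoxy group, and the 1,6-biradical closes to the protected hydroxychromanone A7.
- For: C2 comes from a methyl ether, no reagent is consumed, and ring and carbinol form together. On step economy it is the strongest of the four plans.
- Against: the carbonyl nearer ring A can abstract the same hydrogen through a smaller cyclic transition state and close a five-membered ring, the usual fate of ortho-alkoxyaryl ketones. The biradical is achiral and the reaction has no built-in source of absolute configuration. The excited diketone can also abstract allylic hydrogen from, or add across, either prenyl double bond.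
- Comparison: the chosen plan is longer but sets C3 under catalyst control and keeps both double bonds out of any radical or excited-state step. Their precursors are plain ethers until the sigmatropic step.

Key step: step 9

Remarks on the chemistry:
- Abbreviations: prenyl = 3-methylbut-2-en-1-yl; 1,1-dimethylallyl = 2-methylbut-3-en-2-yl; pivalate = 2,2-dimethylpropanoate; fod = 6,6,7,7,8,8,8-heptafluoro-2,2-dimethyloctane-3,5-dionate. Isoflavanone numbering (O1, C2, C3, C4, C5–C8 on ring A, primed positions on ring B) is used for 14–21.
- In step 8, the triazolium antipode that furnishes the (S)-carbinol is the one used.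

## Route

Step 1
Reactants: 1 2,4,6-trihydroxybenzaldehyde
Product: 2 2,6-dihydroxy-4-methoxybenzaldehyde
Conditions: Me2SO4 (1.0 equiv), K2CO3 (1.0 equiv), acetone, 0 °C → rt
Reagents that add atoms: dimethyl sulfate, COS(=O)(=O)OC
Why: Williamson O-methylation; the 4-hydroxyl is para to the formyl group and not hydrogen-bonded, so it is the most acidic and the one ionised by a single equivalent of base, while the two ortho hydroxyls are held back by the carbonyl.

Step 2
Reactants: 2 2,6-dihydroxy-4-methoxybenzaldehyde; 3 prenyl bromide
Product: 4 2-hydroxy-4-methoxy-6-(prenyloxy)benzaldehyde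
Conditions: 3 (1.05 equiv), K2CO3, acetone, rt
Reagents that add atoms: none
Why: Williamson etherification with an allylic bromide; the two ortho hydroxyls of 2 are equivalent, and once one is alkylated the other is locked in a strong hydrogen bond to the formyl oxygen, which should stop the reaction at the mono-ether.

Step 3
Reactants: 5 2,4-dihydroxyacetophenone
Product: 6 4-acetyl-3-hydroxyphenyl pivalate
Conditions: t-BuCOCl (1.05 equiv), Et3N, CH2Cl2, 0 °C
Reagents that add atoms: pivaloyl chloride, CC(C)(C)C(=O)Cl
Why: Selective O-acylation; the 2-hydroxyl is chelated to the acetyl carbonyl and flanked by it, so the bulky acid chloride should take only the free 4-hydroxyl.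

Step 4
Reactants: 6 4-acetyl-3-hydroxyphenyl pivalate; 7 2-methylbut-3-yn-2-ol
Product: 9 4-acetyl-3-[(2-methylbut-3-yn-2-yl)oxy]phenyl pivalate, via 2-methylbut-3-yn-2-yl trifluoroacetate 8 (not isolated)
Conditions: 7, (CF3CO)2O, DBU, MeCN, −5 °C; then 6, DBU, CuCl2·2H2O (1 mol %), MeCN, 0 °C
Reagents that add atoms: trifluoroacetic anhydride, O=C(OC(=O)C(F)(F)F)C(F)(F)F (its acyl group is carried only by intermediate 8)
Why: Copper-catalysed propargylic etherification; the copper acetylide of 8 loses trifluoroacetate to a copper allenylidene that the phenoxide captures at the tertiary carbon, and DBU ionises the chelated phenol completely so that it can act as the nucleophile.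

Step 5
Reactants: 9 4-acetyl-3-[(2-methylbut-3-yn-2-yl)oxy]phenyl pivalate
Product: 10 4-acetyl-3-[(2-methylbut-3-en-2-yl)oxy]phenyl pivalate
Conditions: H2 (1 atm), Pd/CaCO3–Pb(OAc)2 (Lindlar catalyst), quinoline, EtOAc, rt
Reagents that add atoms: none
Why: Lindlar semihydrogenation; the poisoned catalyst takes the terminal alkyne to the vinyl group and stops, and the ketone, the aryl ester and the tertiary ether are untouched at room temperature.

Step 6
Reactants: 10 4-acetyl-3-[(2-methylbut-3-en-2-yl)oxy]phenyl pivalate
Product: 12 4-(2-bromoacetyl)-3-[(2-methylbut-3-en-2-yl)oxy]phenyl pivalate, via trimethylsilyl enol ether 11 (not isolated)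
Conditions: LiN(SiMe3)2, Me3SiCl, THF, −78 °C; then NBS, THF, −78 → 0 °C
Reagents that add atoms: N-bromosuccinimide, O=C1CCC(=O)N1Br; chlorotrimethylsilane, C[Si](C)(C)Cl (its silyl group is carried only by intermediate 11)
Why: Kinetic enolisation with silyl trapping, then electrophilic bromination of the silyl enol ether; the enol ether is far more nucleophilic than the monosubstituted vinyl group, so bromine should be delivered only to the α-carbon, which free bromine would not guarantee.

Step 7
Reactants: 4 2-hydroxy-4-methoxy-6-(prenyloxy)benzaldehyde; 12 4-(2-bromoacetyl)-3-[(2-methylbut-3-en-2-yl)oxy]phenyl pivalate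
Product: 13 4-{2-[2-formyl-5-methoxy-3-(prenyloxy)phenoxy]acetyl}-3-[(2-methylbut-3-en-2-yl)oxy]phenyl pivalate
Conditions: K2CO3, acetone, 0 °C → rt
Reagents that add atoms: none
Why: Williamson etherification; phenacyl bromides are among the fastest SN2 electrophiles, so even the chelated phenoxide of 4 should be alkylated at or below room temperature, before the activated methylene of the product can condense with the formyl group.

Step 8
Reactants: 13 4-{2-[2-formyl-5-methoxy-3-(prenyloxy)phenoxy]acetyl}-3-[(2-methylbut-3-en-2-yl)oxy]phenyl pivalate
Product: 14 (S)-3-hydroxy-7-methoxy-5-O-prenyl-2'-O-(1,1-dimethylallyl)-4'-O-pivaloylisoflavanone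
Conditions: cis-2-(pentafluorophenyl)-5a,10b-dihydro-4H,6H-indeno[2,1-b][1,2,4]triazolo[4,3-d][1,4]oxazin-2-ium tetrafluoroborate (15 mol %, enantiomer chosen for the (S)-carbinol), Et3N (15 mol %), toluene, rt
Reagents that add atoms: none
Why: Intramolecular crossed aldehyde–ketone benzoin under chiral triazolylidene catalysis, a known entry to 3-hydroxychroman-4-ones; the carbene adds to the formyl group and the Breslow intermediate attacks the tethered ketone in a 6-exo-trig closure that forms C3–C4. The indane wall of the catalyst shields one face of the enaminol, so the ketone is approached on the face that gives the (S)-carbinol, and the weak amine base keeps aldol condensation slow.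

Step 9
Reactants: 14 (S)-3-hydroxy-7-methoxy-5-O-prenyl-2'-O-(1,1-dimethylallyl)-4'-O-pivaloylisoflavanone
Product: 19 (S)-2'-O-demethyl-4'-O-pivaloyl sophonorol F, via ring A C6 dienone 15 (not isolated), via ring A C8 dienone 16 (not isolated), via ring A rearranged 2'-ether 17 (not isolated), via ring B C3' dienone 18 (not isolated)
Conditions: Eu(fod)3 (20 mol %), toluene, 65 °C then 100 °C
Reagents that add atoms: none
Why: The step joins two known aryl ether [3,3] shifts: the Eu(fod)3-assisted Claisen–Cope shift of 5-O-prenyl flavonoids to 8-prenyl-5-hydroxy compounds and the ortho-Claisen shift of aryl 1,1-dimethylallyl ethers. On ring A, europium held between the C4 carbonyl and O5 weakens the O5–allyl bond, the first shift places a 1,1-dimethylallyl group at C6 (15), and a Cope shift carries it to C8 as the linear prenyl group (16), which enolises to the chelated phenol 17. On ring B, one chair-like shift from O2' to C3' turns the tertiary ether into the linear prenyl group (18), and enolisation gives 19. No ring is closed and no stereocentre is created: the sp3 ring carbons of 15, 16 and 18 are erased on enolisation, and C3 lies outside both pericyclic arrays, has no α-hydrogen and stays (S). The selectivity needed on ring A is C8 over C6; it is secured by the crowding of the C6 substituent between the C5 carbonyl and the 7-methoxy group, which speeds the Cope shift, and by the irreversible aromatisation of 16 to a hydrogen-bonded 5-hydroxyl. On ring B, C1' is substituted, so C3' is the only ortho carbon that can rearomatise. Eu(fod)3 is a weak enough Lewis acid to leave the pivalate, the tertiary carbinol and the new double bonds alone. The europium-assisted ring A shift is expected at the lower temperature, and warming completes the ring B shift.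

Step 10
Reactants: 19 (S)-2'-O-demethyl-4'-O-pivaloyl sophonorol F
Product: 20 (S)-4'-O-pivaloyl sophonorol F
Conditions: MeI (1.2 equiv), K2CO3, acetone, rt
Reagents that add atoms: iodomethane, CI
Why: Williamson O-methylation; the 5-hydroxyl is tied up in a hydrogen bond to the C4 carbonyl and the 3-hydroxyl is a tertiary alcohol that carbonate does not ionise, so the 2'-phenoxide is the only nucleophile formed in quantity, and MeI is small enough to reach it between the prenyl group and C3.

Step 11
Reactants: 20 (S)-4'-O-pivaloyl sophonorol F
Product: 21 sophonorol F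
Conditions: K2CO3 (0.3 equiv), MeOH, rt; then aq NH4Cl
Reagents that add atoms: none
Why: Base-catalysed methanolysis of an aryl ester; the phenoxide is a good leaving group, so the pivalate should leave at room temperature. Under these conditions the 5-hydroxyl is ionised, which makes C4 a vinylogous carboxylate and protects the α-ketol from rearrangement, and C3 has no acidic hydrogen and cannot epimerise.

## Compound list

1 | 2,4,6-trihydroxybenzaldehyde | O=Cc1c(O)cc(O)cc1O | starting material
2 | 2,6-dihydroxy-4-methoxybenzaldehyde | COc1cc(O)c(C=O)c(O)c1 | intermediate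
3 | prenyl bromide (1-bromo-3-methylbut-2-ene) | CC(C)=CCBr | starting material
4 | 2-hydroxy-4-methoxy-6-[(3-methylbut-2-en-1-yl)oxy]benzaldehyde | COc1cc(O)c(C=O)c(OCC=C(C)C)c1 | intermediate
5 | 2,4-dihydroxyacetophenone | CC(=O)c1ccc(O)cc1O | starting material
6 | 4-acetyl-3-hydroxyphenyl pivalate | CC(=O)c1ccc(OC(=O)C(C)(C)C)cc1O | intermediate
7 | 2-methylbut-3-yn-2-ol | CC(C)(O)C#C | starting material
8 | 2-methylbut-3-yn-2-yl trifluoroacetate | CC(C)(OC(=O)C(F)(F)F)C#C | intermediate
9 | 4-acetyl-3-[(2-methylbut-3-yn-2-yl)oxy]phenyl pivalate | CC(=O)c1ccc(OC(=O)C(C)(C)C)cc1OC(C)(C)C#C | intermediate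
10 | 4-acetyl-3-[(2-methylbut-3-en-2-yl)oxy]phenyl pivalate | CC(=O)c1ccc(OC(=O)C(C)(C)C)cc1OC(C)(C)C=C | intermediate
11 | 3-[(2-methylbut-3-en-2-yl)oxy]-4-[1-(trimethylsilyloxy)vinyl]phenyl pivalate | C=C(O[Si](C)(C)C)c1ccc(OC(=O)C(C)(C)C)cc1OC(C)(C)C=C | intermediate
12 | 4-(2-bromoacetyl)-3-[(2-methylbut-3-en-2-yl)oxy]phenyl pivalate | BrCC(=O)c1ccc(OC(=O)C(C)(C)C)cc1OC(C)(C)C=C | intermediate
13 | 4-{2-[2-formyl-5-methoxy-3-(3-methylbut-2-en-1-yloxy)phenoxy]acetyl}-3-[(2-methylbut-3-en-2-yl)oxy]phenyl pivalate | COc1cc(OCC=C(C)C)c(C=O)c(OCC(=O)c2ccc(OC(=O)C(C)(C)C)cc2OC(C)(C)C=C)c1 | intermediate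
14 | (3S)-3-hydroxy-7-methoxy-5-(3-methylbut-2-en-1-yloxy)-3-[2-(2-methylbut-3-en-2-yloxy)-4-(pivaloyloxy)phenyl]chroman-4-one | COc1cc(OCC=C(C)C)c2c(c1)OC[C@@](O)(c1ccc(OC(=O)C(C)(C)C)cc1OC(C)(C)C=C)C2=O | intermediate
15 | ring A C6 dienone: 14 with the allyl unit moved from O5 to C6 as a 2-methylbut-3-en-2-yl group, C5 as a ketone, C6 sp3 (either configuration), ring B unchanged | COC1=CC2=C(C(=O)C1C(C)(C)C=C)C(=O)[C@](O)(c1ccc(OC(=O)C(C)(C)C)cc1OC(C)(C)C=C)CO2 | intermediate
16 | ring A C8 dienone: cross-conjugated C5 ketone with the prenyl group on sp3 C8 (either configuration), ring B unchanged | COC1=CC(=O)C2=C(C1CC=C(C)C)OC[C@@](O)(c1ccc(OC(=O)C(C)(C)C)cc1OC(C)(C)C=C)C2=O | intermediate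
17 | (3S)-3,5-dihydroxy-7-methoxy-8-(3-methylbut-2-en-1-yl)-3-[2-(2-methylbut-3-en-2-yloxy)-4-(pivaloyloxy)phenyl]chroman-4-one | COc1cc(O)c2c(c1CC=C(C)C)OC[C@@](O)(c1ccc(OC(=O)C(C)(C)C)cc1OC(C)(C)C=C)C2=O | intermediate
18 | ring B C3' dienone: 17 with the allyl unit moved from O2' to sp3 C3' as a prenyl group (either configuration), C2' as a ketone | COc1cc(O)c2c(c1CC=C(C)C)OC[C@@](O)(C1=CC=C(OC(=O)C(C)(C)C)C(CC=C(C)C)C1=O)C2=O | intermediate
19 | (3S)-3,5-dihydroxy-3-[2-hydroxy-3-(3-methylbut-2-en-1-yl)-4-(pivaloyloxy)phenyl]-7-methoxy-8-(3-methylbut-2-en-1-yl)chroman-4-one | COc1cc(O)c2c(c1CC=C(C)C)OC[C@@](O)(c1ccc(OC(=O)C(C)(C)C)c(CC=C(C)C)c1O)C2=O | intermediate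
20 | (3S)-3,5-dihydroxy-7-methoxy-3-[2-methoxy-3-(3-methylbut-2-en-1-yl)-4-(pivaloyloxy)phenyl]-8-(3-methylbut-2-en-1-yl)chroman-4-one | COc1cc(O)c2c(c1CC=C(C)C)OC[C@@](O)(c1ccc(OC(=O)C(C)(C)C)c(CC=C(C)C)c1OC)C2=O | intermediate
21 | sophonorol F, (3S)-3,5-dihydroxy-3-[4-hydroxy-2-methoxy-3-(3-methylbut-2-en-1-yl)phenyl]-7-methoxy-8-(3-methylbut-2-en-1-yl)chroman-4-one | COc1cc(O)c2c(c1CC=C(C)C)OC[C@@](O)(c1ccc(O)c(CC=C(C)C)c1OC)C2=O | target

## Step count and least certain steps

Total: 11 steps. Longest linear sequence: 9 steps (5 to 21, steps 3 to 11). The ring A aldehyde 4 takes 2 steps and joins at step 7.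

**Step 9 (key step).** Two processes are most likely to go wrong. The C6 dienone may enolise before the Cope shift, leaving the branched allyl group at C6. The Lewis acid may ionise the tertiary allyl aryl ether on ring B, so that the allyl unit is lost and not transferred. The freed 2'-phenol may also add to the new double bond if traces of acid build up.
Fallback: set out from aldehyde 4 and form the ring A bond at the aldehyde stage, where forcing conditions are harmless.
- Heating 4 in N,N-diethylaniline at about 190 °C should carry the prenyl group from oxygen to the para carbon and give 2,6-dihydroxy-4-methoxy-3-prenylbenzaldehyde F1.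
- Allyl bromide and K2CO3 should etherify the hydroxyl not flanked by the prenyl group, giving 6-allyloxy-2-hydroxy-4-methoxy-3-prenylbenzaldehyde F2.
- Williamson coupling of F2 with bromide 12 gives the keto aldehyde F3, and the carbene-catalysed benzoin closure of step 8 gives (S)-5-O-allyl-3-hydroxy-7-methoxy-8-prenyl-2'-O-(1,1-dimethylallyl)-4'-O-pivaloylisoflavanone F4.
- Heating F4 in toluene at 110 °C without any Lewis acid should move only the ring B allyl unit, since the simple allyl ether needs far higher temperatures, and give (S)-5-O-allyl-3,2'-dihydroxy-7-methoxy-8,3'-diprenyl-4'-O-pivaloylisoflavanone F5.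
- Pd(PPh3)4 with morpholine removes the allyl group and returns to 19.

**Step 8.** The formyl group is flanked by two oxygens and is electron-rich, so carbene addition may be slow enough for base-mediated aldol condensation of the methylene onto the aldehyde to win. The bulky 2'-ether may also erode facial discrimination at the ketone.
Fallback: set out from 13 and close the ring without enantiocontrol, using the smaller, more nucleophilic carbene from 3-benzyl-5-(2-hydroxyethyl)-4-methylthiazolium chloride and DBU in t-BuOH. This gives the racemic ketol F6, and preparative chromatography on a chiral stationary phase then gives 14.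

**Step 7.** After O-alkylation the activated methylene may attack the formyl group (aldol condensation and dehydration to a 2-aroylbenzofuran). Bromide 12 may also decompose by internal displacement at the CH2Br carbon by the ether oxygen, with loss of the tertiary allyl group.
Fallback: set out from ketone 10 through its silyl enol ether 11 and avoid both the bromide and the base. Rubottom oxidation (mCPBA, NaHCO3, CH2Cl2, −20 °C) should give 4-[2-(trimethylsilyloxy)acetyl]-3-(1,1-dimethylallyloxy)phenyl pivalate F7 (not isolated). Aqueous citric acid then frees 4-(2-hydroxyacetyl)-3-(1,1-dimethylallyloxy)phenyl pivalate F8. Mitsunobu etherification of F8 with phenol 4 (PPh3, DIAD, THF, 0 °C) returns to 13 under neutral conditions.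

**Step 4.** The phenoxide of 6 is stabilised and crowded by the ortho acetyl group and may capture the copper allenylidene too slowly, so that 8 is consumed by elimination.
Fallback: set out from 6 and install the alkene-level ether directly by palladium-catalysed decarboxylative O-allylation. tert-Butyl 2-methylbut-3-en-2-yl carbonate F9 (from 2-methylbut-3-en-2-ol and Boc2O) with Pd(PPh3)4 in THF at 0 °C should alkylate the phenol at the more substituted allyl terminus and give 10, replacing steps 4 and 5.

**Step 10.** The 5-hydroxyl may be methylated in competition, or the hindered 2'-hydroxyl may react too slowly, so that forcing conditions erode the selectivity.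
Fallback: set out from 14 and methylate while O5 still carries its prenyl group, so that only one phenol exists.
- Heating 14 in toluene at 110 °C without Lewis acid should move only the ring B allyl unit and give (S)-3,2'-dihydroxy-7-methoxy-5-O-prenyl-3'-prenyl-4'-O-pivaloylisoflavanone F10.
- MeI and K2CO3 give the 2'-methyl ether F11.
- Eu(fod)3 at 65 °C then effects the ring A Claisen–Cope shift and returns to 20.

## Further compounds

F1 | step 9 | 2,6-dihydroxy-4-methoxy-3-(3-methylbut-2-en-1-yl)benzaldehyde | COc1cc(O)c(C=O)c(O)c1CC=C(C)C
F2 | step 9 | 6-(allyloxy)-2-hydroxy-4-methoxy-3-(3-methylbut-2-en-1-yl)benzaldehyde | COc1cc(OCC=C)c(C=O)c(O)c1CC=C(C)C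
F3 | step 9 | 4-{2-[3-(allyloxy)-2-formyl-5-methoxy-6-(3-methylbut-2-en-1-yl)phenoxy]acetyl}-3-[(2-methylbut-3-en-2-yl)oxy]phenyl pivalate | COc1cc(OCC=C)c(C=O)c(OCC(=O)c2ccc(OC(=O)C(C)(C)C)cc2OC(C)(C)C=C)c1CC=C(C)C
F4 | step 9 | (3S)-5-(allyloxy)-3-hydroxy-7-methoxy-8-(3-methylbut-2-en-1-yl)-3-[2-(2-methylbut-3-en-2-yloxy)-4-(pivaloyloxy)phenyl]chroman-4-one | COc1cc(OCC=C)c2c(c1CC=C(C)C)OC[C@@](O)(c1ccc(OC(=O)C(C)(C)C)cc1OC(C)(C)C=C)C2=O
F5 | step 9 | (3S)-5-(allyloxy)-3-hydroxy-3-[2-hydroxy-3-(3-methylbut-2-en-1-yl)-4-(pivaloyloxy)phenyl]-7-methoxy-8-(3-methylbut-2-en-1-yl)chroman-4-one | COc1cc(OCC=C)c2c(c1CC=C(C)C)OC[C@@](O)(c1ccc(OC(=O)C(C)(C)C)c(CC=C(C)C)c1O)C2=O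
F6 | step 8 | racemic 3-hydroxy-7-methoxy-5-(3-methylbut-2-en-1-yloxy)-3-[2-(2-methylbut-3-en-2-yloxy)-4-(pivaloyloxy)phenyl]chroman-4-one | COc1cc(OCC=C(C)C)c2c(c1)OCC(O)(c1ccc(OC(=O)C(C)(C)C)cc1OC(C)(C)C=C)C2=O
F7 | step 7 | 3-[(2-methylbut-3-en-2-yl)oxy]-4-[2-(trimethylsilyloxy)acetyl]phenyl pivalate | C[Si](C)(C)OCC(=O)c1ccc(OC(=O)C(C)(C)C)cc1OC(C)(C)C=C
F8 | step 7 | 4-(2-hydroxyacetyl)-3-[(2-methylbut-3-en-2-yl)oxy]phenyl pivalate | OCC(=O)c1ccc(OC(=O)C(C)(C)C)cc1OC(C)(C)C=C
F9 | step 4 | tert-butyl 2-methylbut-3-en-2-yl carbonate | C=CC(C)(C)OC(=O)OC(C)(C)C
F10 | step 10 | (3S)-3-hydroxy-3-[2-hydroxy-3-(3-methylbut-2-en-1-yl)-4-(pivaloyloxy)phenyl]-7-methoxy-5-(3-methylbut-2-en-1-yloxy)chroman-4-one | COc1cc(OCC=C(C)C)c2c(c1)OC[C@@](O)(c1ccc(OC(=O)C(C)(C)C)c(CC=C(C)C)c1O)C2=O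
F11 | step 10 | (3S)-3-hydroxy-7-methoxy-3-[2-methoxy-3-(3-methylbut-2-en-1-yl)-4-(pivaloyloxy)phenyl]-5-(3-methylbut-2-en-1-yloxy)chroman-4-one | COc1cc(OCC=C(C)C)c2c(c1)OC[C@@](O)(c1ccc(OC(=O)C(C)(C)C)c(CC=C(C)C)c1OC)C2=O
A1 | alternative 1 | (S)-5,4'-bis-O-(methoxymethyl) sophonorol F | COc1cc(OCOC)c2c(c1CC=C(C)C)OC[C@@](O)(c1ccc(OCOC)c(CC=C(C)C)c1OC)C2=O
A2 | alternative 1 | 2-{2-[2-methoxy-4-(methoxymethoxy)-3-prenylphenyl]-2-oxoethoxy}-4-methoxy-6-(methoxymethoxy)-3-prenylbenzaldehyde | COc1cc(OCOC)c(C=O)c(OCC(=O)c2ccc(OCOC)c(CC=C(C)C)c2OC)c1CC=C(C)C
A3 | alternative 2 | (S)-α-hydroxy-α-hydroxymethyl deoxybenzoin (seco-chromanone diol) with 5- and 4'-methoxymethyl ethers and a tert-butyldimethylsilyl ether on the ring A oxygen that becomes O1 | COc1cc(OCOC)c(C(=O)[C@@](O)(CO)c2ccc(OCOC)c(CC=C(C)C)c2OC)c(O[Si](C)(C)C(C)(C)C)c1CC=C(C)C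
A4 | alternative 2 | 2-diazo-1,2-diarylethanone precursor of A3 | COc1cc(OCOC)c(C(=O)C(=[N+]=[N-])c2ccc(OCOC)c(CC=C(C)C)c2OC)c(O[Si](C)(C)C(C)(C)C)c1CC=C(C)C
A5 | alternative 2 | formaldehyde | C=O
A6 | alternative 2 | water | O
A7 | alternative 3 | (S)-3-hydroxyisoflavanone with 5- and 4'-pivalates and a 2'-tert-butyldimethylsilyl ether | COc1cc(OC(=O)C(C)(C)C)c2c(c1CC=C(C)C)OC[C@@](O)(c1ccc(OC(=O)C(C)(C)C)c(CC=C(C)C)c1O[Si](C)(C)C(C)(C)C)C2=O
A8 | alternative 3 | benzil precursor of A7 with a methyl ether on the ring A oxygen that becomes O1 | COc1cc(OC(=O)C(C)(C)C)c(C(=O)C(=O)c2ccc(OC(=O)C(C)(C)C)c(CC=C(C)C)c2O[Si](C)(C)C(C)(C)C)c(OC)c1CC=C(C)C
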